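## Retrosynthetic overview

- The C3 hydroxyl of the lactone is removed first (late enolate oxidation, anti to the C5 side chain). This leaves the deoxy lactone 6.
- In 6, the bond between C3 of the central indole and the lactone-bearing CH2 is cut. The nucleophile is not the 2,3'-linked bis-indole but its symmetric 3,3'-isomer 2. The electrophile is the primary triflate 4 of a chiral-pool lactone.
- Enabling feature: the central indole ring carries an indol-3-ylmethyl group at C2 next to an alkyl group at C3. This pattern is the Plancher isomer of a 3-alkyl-3-(indol-3-ylmethyl)-3H-indolium ion. The bridging CH2, flanked by the electron-rich C3' of the outer indole, is an exceptional migrating group.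
- The C3–CH2(bridge) bond of 2 is absent from the target. It is a temporary bond that is exchanged for the C2–CH2 bond in the same operation that forms the new C3–CH2 bond.
- No ring is built. Both indole rings (from 1) and the γ-lactone ring (from 3, which brings the C5 stereocentre) are purchased.

Key step: step 3

Remark on the chemistry: the lactone carbon bearing the side chain reads S in 3–7 and R in 8. This is only because the CIP ranking changes once C3 of the lactone carries oxygen. The spatial arrangement at this carbon never changes. Compound 3 (derived from L-glutamic acid) is taken as commercially available.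

## Route

Step 1
Reactants: 1 1-methyl-1H-indole (2 equiv)
Product: 2 bis(1-methyl-1H-indol-3-yl)methane
Conditions: 37% aq. CH2O (0.5 equiv per indole), p-TsOH·H2O (5 mol %), MeOH, 23 °C
Reagents that add atoms: formaldehyde, C=O
Why: In this double Friedel–Crafts hydroxyalkylation/alkylation, C3 of 1 adds to protonated formaldehyde, the carbinol ionises to the 3-methylene-3H-indolium ion, and a second molecule of 1 captures it at C3; no stereocentre is formed.

Step 2
Reactants: 3 (S)-5-(hydroxymethyl)dihydrofuran-2(3H)-one
Product: 4 [(2S)-5-oxotetrahydrofuran-2-yl]methyl trifluoromethanesulfonate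
Conditions: Tf2O (1.1 equiv), 2,6-lutidine (1.3 equiv), CH2Cl2, −78 → −20 °C; cold aqueous work-up, short silica plug, used at once
Reagents that add atoms: trifluoromethanesulfonic anhydride, O=S(=O)(C(F)(F)F)OS(=O)(=O)C(F)(F)F
Why: This is an O-sulfonylation of a primary alcohol that does not touch the adjacent stereocentre, and the β-acyloxy group slows ionisation enough that such primary triflates can be handled.

Step 3
Reactants: 2 bis(1-methyl-1H-indol-3-yl)methane (1.5 equiv, excess recoverable); 4 [(2S)-5-oxotetrahydrofuran-2-yl]methyl trifluoromethanesulfonate (1.0 equiv)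
Product: 6 (5S)-5-({1-methyl-2-[(1-methyl-1H-indol-3-yl)methyl]-1H-indol-3-yl}methyl)dihydrofuran-2(3H)-one, via 3H-indolium triflate 5 (not isolated)
Conditions: 2,6-di-tert-butyl-4-methylpyridine (1.2 equiv), 4 Å MS, MeNO2, 23 → 50 °C
Reagents that add atoms: none
Why: Proposed new method: the enamine carbon C3 of one of the two equivalent indole rings of 2 displaces triflate from the primary CH2 of 4 (SN2) to form the C3–CH2 bond and the 3,3-disubstituted 3H-indolium ion 5, after which the indol-3-ylmethyl group shifts from C3 to the iminium carbon C2 (Wagner–Meerwein/Plancher 1,2-shift) and the hindered pyridine removes the C2 proton to restore the indole. The closest known reaction type is the C3 alkylation of 3-alkylindoles by alkyl halides with subsequent Plancher rearrangement, the accepted ipso-attack/migration pathway for 2-substitution of 3-substituted indoles; what is new is a functionalised primary triflate as electrophile and a bis(indolyl)methane as the substrate that supplies the migrating group. No ring is closed, and the lactone of 4 cannot interfere because its carbonyl is held in the ring away from the reacting CH2. The lactone stereocentre is preserved because displacement occurs at the neighbouring CH2, and the transient quaternary C3 of 5 may form as either epimer because rearomatisation erases it, so both funnel into the single compound 6. Site selectivity (C3 over C2) rests on the nitrogen-stabilised iminium ion that only C3 attack produces, and the choice of migrating group rests on the azafulvenium-like stabilisation of the indol-3-ylmethyl unit compared with the electron-poor β-acyloxyalkyl chain; a dissociative variant also leads to 6, since C2 is the only open position of the released 3-alkylindole. The non-nucleophilic base keeps the medium acid-free so that 2 is not cleaved by C3 protonation, and the excess of 2 limits a second alkylation of 6.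

Step 4
Reactants: 6 (5S)-5-({1-methyl-2-[(1-methyl-1H-indol-3-yl)methyl]-1H-indol-3-yl}methyl)dihydrofuran-2(3H)-one
Product: 8 chaetoindolone C, via potassium lactone enolate 7 (not isolated)
Conditions: KHMDS (1.1 equiv), THF, −78 °C; then 2-(phenylsulfonyl)-3-phenyloxaziridine (1.2 equiv), −78 °C; AcOH quench at −78 °C
Reagents that add atoms: 2-(phenylsulfonyl)-3-phenyloxaziridine (Davis oxaziridine), O=S(=O)(c1ccccc1)N1OC1c1ccccc1
Why: In this Davis enolate hydroxylation KHMDS removes only the lactone α-proton (more acidic than the diindolyl CH2), the oxaziridine transfers oxygen to the enolate face anti to the large C5 substituent to set the 3,5-trans (3R) configuration, and the enolate should outcompete the indole rings for the oxidant at −78 °C.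

## Compound list

1 | 1-methyl-1H-indole | Cn1ccc2ccccc21 | starting material
2 | bis(1-methyl-1H-indol-3-yl)methane | Cn1cc(Cc2cn(C)c3ccccc23)c2ccccc21 | intermediate
3 | (S)-5-(hydroxymethyl)dihydrofuran-2(3H)-one | OC[C@@H]1CCC(=O)O1 | starting material
4 | [(2S)-5-oxotetrahydrofuran-2-yl]methyl trifluoromethanesulfonate | FC(F)(F)S(=O)(=O)OC[C@@H]1CCC(=O)O1 | intermediate
5 | 1-methyl-3-[(1-methyl-1H-indol-3-yl)methyl]-3-{[(2S)-5-oxotetrahydrofuran-2-yl]methyl}-3H-indol-1-ium triflate (either configuration at C3, not isolated) | C[N+]1=CC(Cc2cn(C)c3ccccc23)(C[C@@H]2CCC(=O)O2)c2ccccc21.[O-]S(=O)(=O)C(F)(F)F | intermediate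
6 | (5S)-5-({1-methyl-2-[(1-methyl-1H-indol-3-yl)methyl]-1H-indol-3-yl}methyl)dihydrofuran-2(3H)-one | Cn1cc(Cc2c(C[C@@H]3CCC(=O)O3)c3ccccc3n2C)c2ccccc21 | intermediate
7 | potassium enolate of 6 (not isolated) | Cn1cc(Cc2c(C[C@@H]3CC=C([O-])O3)c3ccccc3n2C)c2ccccc21.[K+] | intermediate
8 | chaetoindolone C, (3R,5R)-3-hydroxy-5-({1-methyl-2-[(1-methyl-1H-indol-3-yl)methyl]-1H-indol-3-yl}methyl)dihydrofuran-2(3H)-one | Cn1cc(Cc2c(C[C@@H]3C[C@@H](O)C(=O)O3)c3ccccc3n2C)c2ccccc21 | target

## Step count

Total step count: 4.
Longest linear sequence: 3 steps (3 → 4 → 6 → 8, or 1 → 2 → 6 → 8).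

## Steps most likely to fail

**1. Step 3 (Proposed new method).**
- What may go wrong: displacement at the hindered C3 may be slow, so the triflate may decay first. The migrating indolylmethyl unit may escape from the ion pair and transfer to a second molecule of 2. Direct attack through C2 may compete.
- Fallback (known chemistry): it sets out from 1 and 3 and comes back at 6.
- Purchased (1-methyl-1H-indol-2-yl)methanol F1 is condensed with an excess of 1 under catalytic p-TsOH in CH2Cl2 (Friedel–Crafts benzylation). This gives 1-methyl-2-[(1-methyl-1H-indol-3-yl)methyl]-1H-indole F2, whose central C3 is free.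
- In parallel, 3 is converted with TsCl/pyridine into [(2S)-5-oxotetrahydrofuran-2-yl]methyl 4-methylbenzenesulfonate F3.
- F3 is treated with NaOMe in MeOH at 0 °C to give methyl 3-[(2S)-oxiran-2-yl]propanoate F4. The configuration is retained because the alkoxide displaces the primary sulfonate.
- A Lewis acid (catalytic InBr3 or Sc(OTf)3, CH2Cl2) promotes Friedel–Crafts opening of F4 at its terminal carbon by the free C3 of F2. This gives methyl (4S)-4-hydroxy-5-{1-methyl-2-[(1-methyl-1H-indol-3-yl)methyl]-1H-indol-3-yl}pentanoate F5.
- Catalytic p-TsOH in toluene lactonises F5 to 6.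

**2. Step 4.**
- What may go wrong: facial selectivity in the oxygen transfer to the enolate may be poor.
- Fallback: it sets out from 6 and comes back at 8. It moves the stereochemical burden from the enolate face to an SN2 inversion.
- The hydroxylation is run without regard to selectivity, and the 3,5-cis epimer (3S,5R)-3-hydroxy-5-({1-methyl-2-[(1-methyl-1H-indol-3-yl)methyl]-1H-indol-3-yl}methyl)dihydrofuran-2(3H)-one F6 is separated.
- Mitsunobu reaction of F6 (4-nitrobenzoic acid, PPh3, DIAD, THF, 0 °C) inverts C3 and gives the (3R,5R)-4-nitrobenzoate F7.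
- Mild methanolysis (catalytic K2CO3, MeOH, 0 °C, weakly acidic work-up to re-close any opened lactone) releases 8.

**3. Step 2.**
- What may go wrong: the triflate may decompose during isolation, by elimination towards the exocyclic enol lactone or by hydrolysis on silica.
- Fallback: it sets out from 3 and comes back at 4, which is then formed in solution only.
- An Appel reaction (I2, PPh3, imidazole, CH2Cl2) gives the shelf-stable (S)-5-(iodomethyl)dihydrofuran-2(3H)-one F8.
- AgOTf in CH2Cl2 converts F8 into 4 by halide abstraction. The silver salt is filtered off, and the solution is added directly to 2 and the hindered pyridine as in step 3.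

## Further compounds

F1 | step 3 | (1-methyl-1H-indol-2-yl)methanol (purchased) | Cn1c(CO)cc2ccccc21
F2 | step 3 | 1-methyl-2-[(1-methyl-1H-indol-3-yl)methyl]-1H-indole | Cn1cc(Cc2cc3ccccc3n2C)c2ccccc21
F3 | step 3 | [(2S)-5-oxotetrahydrofuran-2-yl]methyl 4-methylbenzenesulfonate | Cc1ccc(cc1)S(=O)(=O)OC[C@@H]1CCC(=O)O1
F4 | step 3 | methyl 3-[(2S)-oxiran-2-yl]propanoate | COC(=O)CC[C@H]1CO1
F5 | step 3 | methyl (4S)-4-hydroxy-5-{1-methyl-2-[(1-methyl-1H-indol-3-yl)methyl]-1H-indol-3-yl}pentanoate | COC(=O)CC[C@H](O)Cc1c(Cc2cn(C)c3ccccc23)n(C)c2ccccc12
F6 | step 4 | (3S,5R)-3-hydroxy-5-({1-methyl-2-[(1-methyl-1H-indol-3-yl)methyl]-1H-indol-3-yl}methyl)dihydrofuran-2(3H)-one | Cn1cc(Cc2c(C[C@@H]3C[C@H](O)C(=O)O3)c3ccccc3n2C)c2ccccc21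
F7 | step 4 | (3R,5R)-5-({1-methyl-2-[(1-methyl-1H-indol-3-yl)methyl]-1H-indol-3-yl}methyl)-2-oxotetrahydrofuran-3-yl 4-nitrobenzoate | Cn1cc(Cc2c(C[C@@H]3C[C@@H](OC(=O)c4ccc(cc4)[N+](=O)[O-])C(=O)O3)c3ccccc3n2C)c2ccccc21
F8 | step 2 | (S)-5-(iodomethyl)dihydrofuran-2(3H)-one | IC[C@@H]1CCC(=O)O1
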